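## Retrosynthetic overview
1. Ester C–O bond: target ⇒ eudesmane-4β,6β-diol + phenol-protected (E)-isoferulic acid. Only the secondary 6β-OH can be acylated.
2. 6β-OH ⇒ α-face hydride reduction of 4β-hydroxyeudesman-6-one ⇒ hydroboration–oxidation of eudesm-5-en-4β-ol (sets 5α-H). C4 carbinol ⇒ MeLi + 15-noreudesm-5-en-4-one.
3. That enone ⇒ 1,2-transposition of the Robinson enone 15-noreudesm-4-en-3-one (C3 deoxygenation, Δ4 dihydroxylation, oxidation, dehydration).
4. Key C–C bond C10–C1 ⇒ intermolecular asymmetric Michael addition of the (R)-1-phenylethylamine imine of (+)-dihydrocarvone to methyl vinyl ketone (sets quaternary C10), then aldol closure C4–C5.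
5. Ring order: ring B is bought (dihydrocarvone, carries C7), ring A is closed second by the Robinson sequence, and the arene arrives last with the acid.

Assumption: eudesmane numbering is used (ring A = C1–C5, C10; ring B = C5–C10; β = the face of the C10 methyl). Commercial (+)-dihydrocarvone is taken as a C2-epimer mixture with a fixed (5R) centre.

## Route

Step 1
Reactants: 1 (+)-dihydrocarvone; 2 (R)-(+)-1-phenylethylamine
Product: 3 (5R)-2-methyl-N-[(1R)-1-phenylethyl]-5-(prop-1-en-2-yl)cyclohexan-1-imine
Conditions: p-TsOH·H2O (1 mol %), toluene, Dean–Stark, reflux, 16 h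
Reagents that add atoms: none
Why: Acid-catalysed ketimine condensation driven by azeotropic removal of water; the C2 epimer ratio of 1 is irrelevant because this centre becomes trigonal in the next step, and C5 (future C7) is not touched.

Step 2
Reactants: 3 ketimine; 4 methyl vinyl ketone
Product: 7 (2S,5R)-2-methyl-2-(3-oxobutyl)-5-(prop-1-en-2-yl)cyclohexan-1-one, via secondary enamine tautomer 5 (not isolated), via Michael adduct imine 6 (not isolated)
Conditions: MVK (1.2 equiv), THF, trace hydroquinone, rt → 40 °C, 48–72 h; then 20% aq AcOH, rt, 2 h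
Reagents that add atoms: water, O
Why: Key fragment-joining step, a d'Angelo asymmetric Michael addition: the more substituted secondary enamine tautomer adds to MVK through a compact aza-ene-type chair transition state on the face anti to the phenyl group of the (R)-auxiliary, so the chain enters trans and the methyl ends cis to the isopropenyl group (future 10β-methyl, quaternary C10), the auxiliary overriding the weak bias of the remote C5 substituent, and mild acid hydrolysis then frees the 1,5-diketone.

Step 3
Reactants: 7 diketone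
Product: 9 15-noreudesma-4,11-dien-3-one [(4aS,7R)-4a-methyl-7-(prop-1-en-2-yl)-4,4a,5,6,7,8-hexahydronaphthalen-2(3H)-one], via cis-fused ketol 8 (not isolated)
Conditions: NaOMe (0.5 equiv), MeOH, rt → 50 °C, 8 h
Reagents that add atoms: none
Why: Intramolecular aldol condensation (second half of a Robinson annulation): the methyl-ketone enolate closes ring A on the ring carbonyl and E1cB loss of water gives the conjugated enone, no stereocentre being at risk (C10 quaternary, C7 not acidic), and the few percent of C10 epimer, a diastereomer, is removed by chromatography here.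

Step 4
Reactants: 9 dienone
Product: 10 15-noreudesm-4-en-3-one [(4aS,7R)-4a-methyl-7-(propan-2-yl)-4,4a,5,6,7,8-hexahydronaphthalen-2(3H)-one]
Conditions: H2 (1 atm), RhCl(PPh3)3 (5 mol %), toluene/EtOH 1:1, rt
Reagents that add atoms: none
Why: Homogeneous hydrogenation with RhCl(PPh3)3 is selective for the unhindered 1,1-disubstituted alkene and leaves the trisubstituted conjugated enone and both stereocentres alone.

Step 5
Reactants: 10 enone
Product: 11 spiro-1,3-dithiolane at C3 of 15-noreudesm-4-ene
Conditions: HSCH2CH2SH (1.5 equiv), BF3·OEt2 (0.3 equiv), AcOH, rt, 2 h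
Reagents that add atoms: ethane-1,2-dithiol, SCCS
Why: Lewis-acid thioketalisation; unlike O-ketals, dithiolanes of enones form without migration of the double bond, so Δ4 stays in place.

Step 6
Reactants: 11 dithiolane
Product: 12 15-noreudesm-4-ene (10β-methyl and 7β-isopropyl)
Conditions: Raney Ni (W-2, deactivated in refluxing acetone), EtOH, reflux, 2 h
Reagents that add atoms: none
Why: Mozingo-type reductive desulfurisation replaces both C–S bonds by C–H, and acetone-deactivated nickel leaves the hindered trisubstituted alkene unreduced.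

Step 7
Reactants: 12 alkene
Product: 13 15-noreudesmane-4α,5α-diol
Conditions: OsO4 (2 mol %), NMO (1.5 equiv), acetone/H2O 9:1, rt, 24 h
Reagents that add atoms: osmium tetroxide, O=[Os](=O)(=O)=O; N-methylmorpholine N-oxide, C[N+]1([O-])CCOCC1; water, O
Why: Upjohn syn-dihydroxylation on the α face, opposite the axial C10 methyl; the facial ratio is not critical because C4 and C5 lose these configurations in steps 8 and 9.

Step 8
Reactants: 13 diol
Product: 14 5α-hydroxy-15-noreudesman-4-one
Conditions: IBX (1.5 equiv), DMSO, rt, 6 h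
Reagents that add atoms: none
Why: IBX oxidation converts only the secondary carbinol and does not cleave the glycol, giving the tertiary α-ketol.

Step 9
Reactants: 14 α-ketol
Product: 16 15-noreudesm-5-en-4-one, via chlorosulfite ester 15 (not isolated)
Conditions: SOCl2 (3 equiv), pyridine, 0 °C, 1 h
Reagents that add atoms: none
Why: Chlorosulfite formation followed by pyridine-induced anti E2 elimination: the axial 5α-leaving group is antiperiplanar to the axial 6β-H, and because C10 is quaternary and C4 is a carbonyl carbon the Δ5 enone is the only alkene that can form.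

Step 10
Reactants: 16 enone
Product: 17 eudesm-5-en-4β-ol (4α-methyl)
Conditions: MeLi (2 equiv), Et2O, −78 °C, 1 h; then H2O
Reagents that add atoms: methyllithium, [Li]C
Why: 1,2-addition of a hard organolithium to the enone; the axial β trajectory at C4 is blocked by the syn-axial C10 methyl, so methyl enters equatorially from the α face and sets 4α-methyl/4β-hydroxyl.

Step 11
Reactants: 17 allylic alcohol
Product: 19 5αH-eudesmane-4β,6α-diol, via C6 alkylborane 18 (not isolated)
Conditions: BH3·THF (3 equiv), THF, 0 °C → rt, 16 h; then aq NaOH, 30% H2O2, 0 °C → rt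
Reagents that add atoms: hydrogen peroxide, OO
Why: Brown hydroboration–oxidation: boron goes to the less substituted C6 and H to C5 in a syn addition on the α face (the β face is screened by the C10 methyl, the 4β-oxygen and the 7β-isopropyl group), which sets 5α-H (trans-decalin) and, after C–B oxidation with retention, 6α-OH.

Step 12
Reactants: 19 4β,6α-diol
Product: 20 4β-hydroxy-5αH-eudesman-6-one
Conditions: Dess–Martin periodinane (1.3 equiv), pyridine (3 equiv), CH2Cl2, 0 °C → rt
Reagents that add atoms: none
Why: Dess–Martin oxidation touches only the secondary alcohol, and the pyridine-buffered medium avoids retro-aldol cleavage, dehydration of the β-hydroxy ketone and epimerisation at C5 or C7.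

Step 13
Reactants: 20 hydroxy ketone
Product: 21 5αH-eudesmane-4β,6β-diol
Conditions: Li[HB(s-Bu)3] (3 equiv), THF, −78 → 0 °C; then H2O, aq NaOH, 30% H2O2, 0 °C
Reagents that add atoms: none
Why: Steric-approach-controlled ketone reduction: the bulky trialkylborohydride can reach C6 only from the open α (equatorial) side because the β face carries the syn-axial C10 methyl and 4β-OH, so the axial 6β-alcohol is formed.

Step 14
Reactants: 22 (E)-isoferulic acid
Product: 24 (E)-3-[3-(tert-butyldimethylsilyloxy)-4-methoxyphenyl]prop-2-enoic acid, via bis-silylated acid 23 (not isolated)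
Conditions: TBSCl (2.5 equiv), imidazole (5 equiv), DMF, rt, 12 h; then AcOH/THF/H2O 3:1:1, rt, 2 h
Reagents that add atoms: tert-butyldimethylsilyl chloride, CC(C)(C)[Si](C)(C)Cl
Why: Exhaustive silylation followed by selective hydrolysis of the far more labile silyl ester leaves the phenol masked as its aryl TBS ether, and the E alkene is untouched.

Step 15
Reactants: 21 4β,6β-diol; 24 O-TBS-isoferulic acid
Product: 26 4β-hydroxy-5αH-eudesman-6β-yl (E)-3-[3-(tert-butyldimethylsilyloxy)-4-methoxyphenyl]prop-2-enoate, via O-acylisourea 25 (not isolated)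
Conditions: 24 (3 equiv), DCC (3 equiv), DMAP (1 equiv), toluene, 70 °C, 24 h
Reagents that add atoms: none
Why: Steglich esterification under forcing conditions (excess activated acid, stoichiometric DMAP, heat) acylates the hindered secondary 6β-OH with retention at C6, while the tertiary 4β-OH is inert.

Step 16
Reactants: 26 silyl-protected ester
Product: 27 target CNP0291757.1
Conditions: n-Bu4NF (1.1 equiv), AcOH (1.1 equiv), THF, 0 °C, 30 min
Reagents that add atoms: none
Why: Fluoride-induced cleavage of the aryl silyl ether, buffered by AcOH so that neither the cinnamate ester nor the tertiary alcohol is affected, releases the target.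

## Compound list
1 | (+)-dihydrocarvone, (2R,5R)-2-methyl-5-(prop-1-en-2-yl)cyclohexan-1-one (commercial material also holds the 2S epimer) | C[C@@H]1CC[C@H](CC1=O)C(C)=C | starting material
2 | (R)-(+)-1-phenylethylamine | C[C@@H](N)c1ccccc1 | starting material
3 | (5R)-2-methyl-N-[(1R)-1-phenylethyl]-5-(prop-1-en-2-yl)cyclohexan-1-imine (C2 epimers) | CC1CC[C@H](CC1=N[C@H](C)c2ccccc2)C(C)=C | intermediate
4 | methyl vinyl ketone (but-3-en-2-one) | CC(=O)C=C | starting material
5 | secondary enamine tautomer of 3, (5R)-2-methyl-N-[(1R)-1-phenylethyl]-5-(prop-1-en-2-yl)cyclohex-1-en-1-amine (not isolated) | CC1=C(N[C@H](C)c2ccccc2)C[C@@H](CC1)C(C)=C | intermediate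
6 | Michael adduct imine, the ring-carbonyl N-[(1R)-1-phenylethyl] imine of 7 (not isolated) | CC(=O)CC[C@]1(C)CC[C@H](CC1=N[C@H](C)c2ccccc2)C(C)=C | intermediate
7 | (2S,5R)-2-methyl-2-(3-oxobutyl)-5-(prop-1-en-2-yl)cyclohexan-1-one (methyl cis to isopropenyl) | CC(=O)CC[C@]1(C)CC[C@H](CC1=O)C(C)=C | intermediate
8 | 5β-hydroxy-15-noreudesm-11-en-3-one, cis-fused ketol (not isolated) | C1[C@]2(O)CC(=O)CC[C@]2(C)CC[C@H]1C(C)=C | intermediate
9 | 15-noreudesma-4,11-dien-3-one, (4aS,7R) | C1C2=CC(=O)CC[C@]2(C)CC[C@H]1C(C)=C | intermediate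
10 | 15-noreudesm-4-en-3-one, (4aS,7R) | C1C2=CC(=O)CC[C@]2(C)CC[C@H]1C(C)C | intermediate
11 | C3 spiro-1,3-dithiolane of 15-noreudesm-4-ene | C1C2=CC3(SCCS3)CC[C@]2(C)CC[C@H]1C(C)C | intermediate
12 | 15-noreudesm-4-ene (10β-Me, 7β-iPr) | C1C2=CCCC[C@]2(C)CC[C@H]1C(C)C | intermediate
13 | 15-noreudesmane-4α,5α-diol | C1[C@]2(O)[C@](C)(CCC[C@H]2O)CC[C@H]1C(C)C | intermediate
14 | 5α-hydroxy-15-noreudesman-4-one | C1[C@]2(O)[C@](C)(CCCC2=O)CC[C@H]1C(C)C | intermediate
15 | 5α-chlorosulfite ester of 14 (not isolated) | C1[C@]2(OS(=O)Cl)[C@](C)(CCCC2=O)CC[C@H]1C(C)C | intermediate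
16 | 15-noreudesm-5-en-4-one | C1=C2[C@](C)(CCCC2=O)CC[C@H]1C(C)C | intermediate
17 | eudesm-5-en-4β-ol (4α-methyl) | C1=C2[C@](C)(CCC[C@]2(C)O)CC[C@H]1C(C)C | intermediate
18 | (4β-hydroxy-5αH-eudesman-6α-yl)borane, drawn as the monoalkylborane; any O–B bond at C4 is cleaved in the work-up (not isolated) | B[C@@H]1[C@@H]2[C@](C)(CCC[C@]2(C)O)CC[C@H]1C(C)C | intermediate
19 | 5αH-eudesmane-4β,6α-diol | O[C@@H]1[C@@H]2[C@](C)(CCC[C@]2(C)O)CC[C@H]1C(C)C | intermediate
20 | 4β-hydroxy-5αH-eudesman-6-one | O=C1[C@@H]2[C@](C)(CCC[C@]2(C)O)CC[C@H]1C(C)C | intermediate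
21 | 5αH-eudesmane-4β,6β-diol | O[C@H]1[C@@H]2[C@](C)(CCC[C@]2(C)O)CC[C@H]1C(C)C | intermediate
22 | (E)-isoferulic acid, (E)-3-(3-hydroxy-4-methoxyphenyl)prop-2-enoic acid | COc1ccc(/C=C/C(=O)O)cc1O | starting material
23 | tert-butyldimethylsilyl (E)-3-[3-(tert-butyldimethylsilyloxy)-4-methoxyphenyl]prop-2-enoate (not isolated) | COc1ccc(/C=C/C(=O)O[Si](C)(C)C(C)(C)C)cc1O[Si](C)(C)C(C)(C)C | intermediate
24 | (E)-3-[3-(tert-butyldimethylsilyloxy)-4-methoxyphenyl]prop-2-enoic acid | COc1ccc(/C=C/C(=O)O)cc1O[Si](C)(C)C(C)(C)C | intermediate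
25 | O-acylisourea from 24 and DCC (not isolated) | COc1ccc(/C=C/C(=O)OC(=NC2CCCCC2)NC2CCCCC2)cc1O[Si](C)(C)C(C)(C)C | intermediate
26 | 4β-hydroxy-5αH-eudesman-6β-yl (E)-3-[3-(tert-butyldimethylsilyloxy)-4-methoxyphenyl]prop-2-enoate | COc1ccc(/C=C/C(=O)O[C@H]2[C@@H]3[C@](C)(CCC[C@]3(C)O)CC[C@H]2C(C)C)cc1O[Si](C)(C)C(C)(C)C | intermediate
27 | (1R,2S,4aR,8S,8aS)-8-hydroxy-4a,8-dimethyl-2-(propan-2-yl)decahydronaphthalen-1-yl (2E)-3-(3-hydroxy-4-methoxyphenyl)prop-2-enoate (6β-isoferuloyloxyeudesman-4β-ol) | COc1ccc(/C=C/C(=O)O[C@H]2[C@@H]3[C@](C)(CCC[C@]3(C)O)CC[C@H]2C(C)C)cc1O | target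

## Step count and risks
Total step count: 16.
Longest linear sequence: 15 steps (steps 1–13, 15 and 16). Step 14 is the one-step side branch.

**Step 6.** Raney Ni may saturate or shift the Δ4 double bond while it cleaves the C–S bonds. The fallback sets out from 10 and comes back at 12, by-passing 11, through a sulfur-free ionic deoxygenation. Luche reduction of 10 (NaBH4, CeCl3·7H2O, MeOH, 0 °C, axial hydride delivery) gives 15-noreudesm-4-en-3β-ol F1. Hydrogenolysis of this allylic alcohol with AlHCl2 (made from LiAlH4 and AlCl3, Et2O, reflux) puts hydride on the less hindered C3 end of the allyl cation. This keeps the trisubstituted Δ4 alkene of 12.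

**Step 11.** The trisubstituted alkene of 17 lies between a fully substituted C4 and the isopropyl-bearing C7, so hydroboration may be slow or leak to the β face. The fallback sets out from 16 and comes back at 19, replacing steps 10 and 11 by a conjugate borylation before the methyl addition.
- B2pin2, CuCl, NaOt-Bu, DPEphos and MeOH in THF at rt add boron to C6 from the α face. Protonation and equilibration α to the C4 ketone give trans-fused 6α-(pinacolatoboryl)-5αH-15-noreudesman-4-one F2.
- NaBO3·4H2O in THF/H2O oxidises the C–B bond with retention to 6α-hydroxy-5αH-15-noreudesman-4-one F3.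
- Excess MeLi/CeCl3 in THF at −78 °C first makes the C6 alkoxide, which cannot be eliminated, and then adds methyl equatorially from the α face to give 19.

**Step 15.** The axial 6β-OH is flanked by the isopropyl group and is syn-axial to the C10 methyl and 4β-OH, so the bulky cinnamoyl donor may react poorly. The fallback sets out from 21 and comes back at 26, building the cinnamate on the alcohol by olefination.
- Diethylphosphonoacetic acid, DCC and DMAP in CH2Cl2 acylate 21 through a small, ketene-like acyl donor. This gives 4β-hydroxy-5αH-eudesman-6β-yl 2-(diethoxyphosphoryl)acetate F4.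
- Commercial isovanillin is silylated (TBSCl, imidazole, DMF) to 3-(tert-butyldimethylsilyloxy)-4-methoxybenzaldehyde F5.
- A Masamune–Roush Horner–Wadsworth–Emmons reaction of F4 with F5 (LiCl, DBU, MeCN, rt) forms the E alkene and gives 26.

## Further compounds
F1 | step 6 | 15-noreudesm-4-en-3β-ol | C1C2=C[C@@H](O)CC[C@]2(C)CC[C@H]1C(C)C
F2 | step 11 | 6α-(4,4,5,5-tetramethyl-1,3,2-dioxaborolan-2-yl)-5αH-15-noreudesman-4-one | CC1(C)OB(OC1(C)C)[C@@H]2[C@@H]3[C@](C)(CCCC3=O)CC[C@H]2C(C)C
F3 | step 11 | 6α-hydroxy-5αH-15-noreudesman-4-one | O[C@@H]1[C@@H]2[C@](C)(CCCC2=O)CC[C@H]1C(C)C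
F4 | step 15 | 4β-hydroxy-5αH-eudesman-6β-yl 2-(diethoxyphosphoryl)acetate | CCOP(=O)(OCC)CC(=O)O[C@H]1[C@@H]2[C@](C)(CCC[C@]2(C)O)CC[C@H]1C(C)C
F5 | step 15 | 3-(tert-butyldimethylsilyloxy)-4-methoxybenzaldehyde | COc1ccc(C=O)cc1O[Si](C)(C)C(C)(C)C
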